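**Overview**

- Bonds cut: after the three O-benzyl groups, lower ring C is opened at C4–C4a (arene–epoxide bond) and at O1–C2 (aryl ether). This leaves a 4-(2,4,6-trihydroxyphenyl)flavan and a C9 aryl epoxy alcohol. The interflavan C4–C6 bond (flavan-4-ol + phloroglucinol) and upper C2–aryl (chromone + arylboronic acid) are cut next.
- Forward order: upper rings A and C come with 7-hydroxychromone, ring B is added at C2, the phloroglucinol ring (future lower ring A) is attached at C4, the C9 unit is hung on its para oxygen, and lower ring C closes last.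
- Enabling feature: in lower ring A, C6 (bonded to upper C4) lies between C5–OH and C7–OH and para to C8a–O1. While lower ring C (O1, C2, C3, C4) is absent, this ring is a 2-substituted phloroglucinol with one unflanked para OH and two CH carbons that exchange by rotation about the C4–C6 bond. Closing C4–C4a on either carbon can therefore only give the 4→6 constitution.
- Stereochemistry: upper C2 (S) from catalytic asymmetric conjugate arylation; upper C4 (R, 2,4-trans) relayed from C2 in the Friedel–Crafts step; lower C3 (R) from a Sharpless kinetic-resolution epoxidation; lower C2 (R, 2,3-cis) from the same epoxy alcohol by Mitsunobu inversion.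

Key step: step 8

Assumption: the (R) enantiomer of the ligand t-BuPyOx [4-tert-butyl-2-(pyridin-2-yl)-4,5-dihydrooxazole] is taken to give the 2S flavanone in step 4, by transfer of the facial model known for cyclic enones to the chromone; if the sense proves opposite, the (S) ligand is used and nothing else changes.

**Route**

Step 1
Reactants: 1 4-(benzyloxy)benzaldehyde; 2 vinylmagnesium bromide
Product: 3 (±)-1-[4-(benzyloxy)phenyl]prop-2-en-1-ol
Conditions: 2 (1.2 equiv), THF, −78 to 0 °C; then aq NH4Cl
Reagents that add atoms: none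
Why: Grignard 1,2-addition of the vinyl nucleophile to the aldehyde should give the racemic allylic alcohol, and no stereocontrol is sought because step 2 resolves it.

Step 2
Reactants: 3 (±)-1-[4-(benzyloxy)phenyl]prop-2-en-1-ol
Product: 4 (S)-[4-(benzyloxy)phenyl][(2R)-oxiran-2-yl]methanol (erythro epoxy alcohol)
Conditions: Ti(OiPr)4 (10 mol %), L-(+)-diisopropyl tartrate (15 mol %), t-BuOOH (0.45 equiv), 4 Å molecular sieves, CH2Cl2, −20 °C
Reagents that add atoms: tert-butyl hydroperoxide, CC(C)(C)OO
Why: In this Sharpless kinetic resolution (titanium tartrate epoxidation of a secondary allylic alcohol) the L-(+)-tartrate catalyst should epoxidise the R alcohol much faster than the S alcohol and with erythro selectivity, so that the new oxirane carbon is set as R by the tartrate and the carbinol carbon (S only by a change of CIP priorities) is selected from the racemate, the S alcohol staying behind.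

Step 3
Reactants: 5 7-hydroxychromone
Product: 6 7-(benzyloxy)chromone
Conditions: BnBr (1.2 equiv), K2CO3, acetone, reflux
Reagents that add atoms: benzyl bromide, BrCc1ccccc1
Why: Williamson O-alkylation of the only acidic hydroxyl should be clean, since the chromone ring tolerates carbonate.

Step 4
Reactants: 6 7-(benzyloxy)chromone; 7 [4-(benzyloxy)phenyl]boronic acid
Product: 8 (2S)-7-(benzyloxy)-2-[4-(benzyloxy)phenyl]chroman-4-one
Conditions: 7 (2 equiv), Pd(OCOCF3)2 (5 mol %), (R)-t-BuPyOx (6 mol %), NH4PF6 (30 mol %), H2O (5 equiv), ClCH2CH2Cl, 60 °C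
Reagents that add atoms: none
Why: This is an enantioselective conjugate addition of an arylboronic acid (Hayashi–Miyaura type) catalysed by cationic divalent palladium with a pyridine-oxazoline ligand, in which the aryl–palladium species inserts the chromone C2=C3 bond, water protonates the palladium enolate, and the tert-butyl group of the ligand selects the enone face so that C2 is formed as S.

Step 5
Reactants: 8 (2S)-7-(benzyloxy)-2-[4-(benzyloxy)phenyl]chroman-4-one
Product: 9 (2S,4S)-7-(benzyloxy)-2-[4-(benzyloxy)phenyl]chroman-4-ol (2,4-cis)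
Conditions: NaBH4, THF–MeOH, −10 to 0 °C
Reagents that add atoms: none
Why: Borohydride 1,2-reduction of the ketone, run cold and directly after step 4 so that C2 is not racemised by retro-oxa-Michael opening, should deliver hydride axially to give the 2,4-cis alcohol, although the C4 configuration is erased in step 6.

Step 6
Reactants: 9 (2S,4S)-7-(benzyloxy)-2-[4-(benzyloxy)phenyl]chroman-4-ol; 10 phloroglucinol
Product: 11 2-{(2S,4R)-7-(benzyloxy)-2-[4-(benzyloxy)phenyl]chroman-4-yl}benzene-1,3,5-triol (2,4-trans)
Conditions: 10 (5 equiv), BF3·OEt2 (0.2 equiv), 1,4-dioxane, 15 °C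
Reagents that add atoms: none
Why: In this acid-catalysed Friedel–Crafts alkylation (SN1) the C4 cation, stabilised by O1 and the para 7-benzyloxy group, is captured by excess phloroglucinol, whose three CH positions are equivalent, and pseudoaxial attack anti to the equatorial 2-aryl group of the half-chair should set C4 as R (2,4-trans), any cis epimer being removed by chromatography.

Step 7
Reactants: 11 2-{(2S,4R)-7-(benzyloxy)-2-[4-(benzyloxy)phenyl]chroman-4-yl}benzene-1,3,5-triol; 4 (S)-[4-(benzyloxy)phenyl][(2R)-oxiran-2-yl]methanol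
Product: 12 5-{(R)-[4-(benzyloxy)phenyl][(2R)-oxiran-2-yl]methoxy}-2-{(2S,4R)-7-(benzyloxy)-2-[4-(benzyloxy)phenyl]chroman-4-yl}benzene-1,3-diol
Conditions: 11 (1.3 equiv), 4 (1.0 equiv), PPh3, DIAD (slow addition), THF, 0 °C to rt
Reagents that add atoms: none
Why: In this Mitsunobu etherification the unflanked para hydroxyl (the two others sit beside the bulky flavan-4-yl group) should displace the oxyphosphonium of the secondary carbinol by SN2 with inversion (S to R), the oxirane being untouched and its inductive effect disfavouring an SN1 path.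

Step 8
Reactants: 12 5-{(R)-[4-(benzyloxy)phenyl][(2R)-oxiran-2-yl]methoxy}-2-{(2S,4R)-7-(benzyloxy)-2-[4-(benzyloxy)phenyl]chroman-4-yl}benzene-1,3-diol
Product: 13 (2R,3R)-2-[4-(benzyloxy)phenyl]-6-{(2S,4R)-7-(benzyloxy)-2-[4-(benzyloxy)phenyl]chroman-4-yl}chroman-3,5,7-triol
Conditions: (CF3)2CHOH, 0.005 M, 0 °C to rt
Reagents that add atoms: none
Why: Hexafluoroisopropanol hydrogen-bonds to the oxirane oxygen, and the ring CH carbon ortho to the new ether oxygen (also ortho and para to the two free hydroxyls) attacks the terminal CH2 in an SN2-like Friedel–Crafts alkylation followed by rearomatisation, which forms lower C4–C4a and releases the 3-OH. The closest known reaction type is the intramolecular Friedel–Crafts epoxy-arene cyclisation of electron-rich aryl glycidyl ethers to chroman-3-ols, promoted by fluorinated alcohols or by AuCl3/AgOSO2CF3. Lower ring C closes in the 6-endo-tet mode (both oxirane carbons become ring members); the 5-exo attack on the internal carbon is more hindered and badly aligned for an arene nucleophile. No stereocentre is formed: lower C3 (R) is the oxirane carbon of step 2, whose C–O bond stays intact, and lower C2 (R) is the ether carbon of step 7, so the 2,3-cis relation is carried in by the substrate. The step needs endo over exo opening and activation of the epoxide without heterolysis of the 4-benzyloxybenzylic C2–O bond, which the primary terminus, the highly nucleophilic phloroglucinol mono-ether ring, the electron-withdrawing oxirane next to C2 and cold, dilute conditions should secure. The two ortho CH carbons exchange by rotation about the C4–aryl bond, so attack by either gives the same 4→6 product.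

Step 9
Reactants: 13 (2R,3R)-2-[4-(benzyloxy)phenyl]-6-{(2S,4R)-7-(benzyloxy)-2-[4-(benzyloxy)phenyl]chroman-4-yl}chroman-3,5,7-triol
Product: 14 (2R,3R)-6-[(2S,4R)-7-hydroxy-2-(4-hydroxyphenyl)chroman-4-yl]-2-(4-hydroxyphenyl)chroman-3,5,7-triol (target)
Conditions: H2 (1 atm), Pd(OH)2/C, THF–MeOH, rt
Reagents that add atoms: none
Why: Catalytic hydrogenolysis should remove the three benzyl aryl ethers under neutral conditions, since the cyclic benzylic C2–O1 ethers and the C4–C6 bond are cleaved far more slowly and no base is present that could epimerise C2 through a quinone methide.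

**Compound list**

1 | 4-(benzyloxy)benzaldehyde | O=Cc1ccc(OCc2ccccc2)cc1 | starting material
2 | vinylmagnesium bromide | C=C[Mg]Br | starting material
3 | (±)-1-[4-(benzyloxy)phenyl]prop-2-en-1-ol | OC(C=C)c1ccc(OCc2ccccc2)cc1 | intermediate
4 | (S)-[4-(benzyloxy)phenyl][(2R)-oxiran-2-yl]methanol | O[C@@H](c1ccc(OCc2ccccc2)cc1)[C@H]1CO1 | intermediate
5 | 7-hydroxychromone | O=c1ccoc2cc(O)ccc12 | starting material
6 | 7-(benzyloxy)chromone | O=c1ccoc2cc(OCc3ccccc3)ccc12 | intermediate
7 | [4-(benzyloxy)phenyl]boronic acid | OB(O)c1ccc(OCc2ccccc2)cc1 | starting material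
8 | (2S)-7-(benzyloxy)-2-[4-(benzyloxy)phenyl]chroman-4-one | O=C1C[C@@H](c2ccc(OCc3ccccc3)cc2)Oc2cc(OCc3ccccc3)ccc12 | intermediate
9 | (2S,4S)-7-(benzyloxy)-2-[4-(benzyloxy)phenyl]chroman-4-ol | O[C@H]1C[C@@H](c2ccc(OCc3ccccc3)cc2)Oc2cc(OCc3ccccc3)ccc12 | intermediate
10 | phloroglucinol (benzene-1,3,5-triol) | Oc1cc(O)cc(O)c1 | starting material
11 | 2-{(2S,4R)-7-(benzyloxy)-2-[4-(benzyloxy)phenyl]chroman-4-yl}benzene-1,3,5-triol | Oc1cc(O)c([C@@H]2C[C@@H](c3ccc(OCc4ccccc4)cc3)Oc3cc(OCc4ccccc4)ccc32)c(O)c1 | intermediate
12 | 5-{(R)-[4-(benzyloxy)phenyl][(2R)-oxiran-2-yl]methoxy}-2-{(2S,4R)-7-(benzyloxy)-2-[4-(benzyloxy)phenyl]chroman-4-yl}benzene-1,3-diol | c1(O[C@H](c2ccc(OCc3ccccc3)cc2)[C@H]2CO2)cc(O)c([C@@H]2C[C@@H](c3ccc(OCc4ccccc4)cc3)Oc3cc(OCc4ccccc4)ccc32)c(O)c1 | intermediate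
13 | (2R,3R)-2-[4-(benzyloxy)phenyl]-6-{(2S,4R)-7-(benzyloxy)-2-[4-(benzyloxy)phenyl]chroman-4-yl}chroman-3,5,7-triol | O[C@@H]1Cc2c(O)c([C@@H]3C[C@@H](c4ccc(OCc5ccccc5)cc4)Oc4cc(OCc5ccccc5)ccc43)c(O)cc2O[C@@H]1c1ccc(OCc2ccccc2)cc1 | intermediate
14 | (2R,3R)-6-[(2S,4R)-7-hydroxy-2-(4-hydroxyphenyl)chroman-4-yl]-2-(4-hydroxyphenyl)chroman-3,5,7-triol | Oc1ccc([C@@H]2C[C@@H](c3c(O)cc4c(c3O)C[C@@H](O)[C@@H](c3ccc(O)cc3)O4)c3ccc(O)cc3O2)cc1 | target

**Step count and risks**

Total step count: 9. Longest linear sequence: 7 steps (steps 3 to 9, from 7-hydroxychromone 5); the epoxy alcohol 4 is made in 2 steps and enters at step 7.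

Steps most likely to fail:

Step 8 (ring closure). The 4-benzyloxybenzylic C2–O bond may ionise in the protic, ionising medium, which would scramble lower C2 or shift the aryl group. The epoxide may also be opened by a free phenol of a second molecule before the ring carbon attacks. Fallback: setting out from 12, both free phenols are benzylated (BnBr, K2CO3, DMF, 20 °C, which the epoxide tolerates) to give the bis-benzyl epoxy ether F1. This non-phenolic 3,5-dialkoxyphenyl ether is closed in an aprotic medium with catalytic AuCl3/AgOSO2CF3 in ClCH2CH2Cl, with no ionising solvent and no phenolic nucleophile present, to give the penta-O-benzyl flavan-3-ol F2. Hydrogenolysis of all five benzyl ethers under the conditions of step 9 comes back to the route at 14.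

Step 7 (Mitsunobu). Etherification may occur at a flanking hydroxyl or twice. The activated, electron-rich benzylic carbinol may also ionise in part, so that inversion is incomplete. Fallback: setting out from 11, the unflanked para hydroxyl is silylated with the bulky chloride iPr3SiCl (imidazole, DMF, 0 °C) to give the para-O-triisopropylsilyl ether F3. The two hindered hydroxyls are acetylated (Ac2O, pyridine, 4-(dimethylamino)pyridine) to give the silyl ether diacetate F4. The silyl group is removed with HF·pyridine in THF to give the mono-phenol diacetate F5, whose single free hydroxyl is made more acidic by the two acetoxy groups. Mitsunobu coupling of F5 with 4 (PPh3, DIAD, toluene, 0 °C) then has one site only and should give the diacetate epoxy ether F6. Brief methanolysis (K2CO3, MeOH, 0 °C) removes both acetates and comes back to the route at 12.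

Step 2 (kinetic-resolution epoxidation). The rate difference between the enantiomers of the aryl vinyl carbinol may be too small. The electron-rich benzylic epoxy alcohol may also be opened on titanium during the slow, sub-stoichiometric run. Either would leave the collected epoxy alcohol with insufficient enantiomeric and erythro purity. Fallback: setting out from 3, a first resolution with the enantiomeric tartrate (Ti(OiPr)4, D-(−)-diisopropyl tartrate, t-BuOOH 0.6 equiv, 4 Å molecular sieves, CH2Cl2, −20 °C) is run past half conversion. The S alcohol is consumed and the slow-reacting (R)-allylic alcohol F7 is recovered; its purity rises with conversion and does not depend on the survival of any epoxide. A short, matched epoxidation of F7 with Ti(OiPr)4, L-(+)-diisopropyl tartrate and a full equivalent of t-BuOOH then comes back to the route at 4.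

**Further compounds**

F1 | step 8 | 1,3-bis(benzyloxy)-5-{(R)-[4-(benzyloxy)phenyl][(2R)-oxiran-2-yl]methoxy}-2-{(2S,4R)-7-(benzyloxy)-2-[4-(benzyloxy)phenyl]chroman-4-yl}benzene | c1(O[C@H](c2ccc(OCc3ccccc3)cc2)[C@H]2CO2)cc(OCc2ccccc2)c([C@@H]2C[C@@H](c3ccc(OCc4ccccc4)cc3)Oc3cc(OCc4ccccc4)ccc32)c(OCc2ccccc2)c1
F2 | step 8 | (2R,3R)-5,7-bis(benzyloxy)-2-[4-(benzyloxy)phenyl]-6-{(2S,4R)-7-(benzyloxy)-2-[4-(benzyloxy)phenyl]chroman-4-yl}chroman-3-ol | O[C@@H]1Cc2c(OCc3ccccc3)c([C@@H]3C[C@@H](c4ccc(OCc5ccccc5)cc4)Oc4cc(OCc5ccccc5)ccc43)c(OCc3ccccc3)cc2O[C@@H]1c1ccc(OCc2ccccc2)cc1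
F3 | step 7 | 2-{(2S,4R)-7-(benzyloxy)-2-[4-(benzyloxy)phenyl]chroman-4-yl}-5-[(triisopropylsilyl)oxy]benzene-1,3-diol | c1(O[Si](C(C)C)(C(C)C)C(C)C)cc(O)c([C@@H]2C[C@@H](c3ccc(OCc4ccccc4)cc3)Oc3cc(OCc4ccccc4)ccc32)c(O)c1
F4 | step 7 | 2-{(2S,4R)-7-(benzyloxy)-2-[4-(benzyloxy)phenyl]chroman-4-yl}-5-[(triisopropylsilyl)oxy]-1,3-phenylene diacetate | c1(O[Si](C(C)C)(C(C)C)C(C)C)cc(OC(C)=O)c([C@@H]2C[C@@H](c3ccc(OCc4ccccc4)cc3)Oc3cc(OCc4ccccc4)ccc32)c(OC(C)=O)c1
F5 | step 7 | 2-{(2S,4R)-7-(benzyloxy)-2-[4-(benzyloxy)phenyl]chroman-4-yl}-5-hydroxy-1,3-phenylene diacetate | Oc1cc(OC(C)=O)c([C@@H]2C[C@@H](c3ccc(OCc4ccccc4)cc3)Oc3cc(OCc4ccccc4)ccc32)c(OC(C)=O)c1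
F6 | step 7 | 5-{(R)-[4-(benzyloxy)phenyl][(2R)-oxiran-2-yl]methoxy}-2-{(2S,4R)-7-(benzyloxy)-2-[4-(benzyloxy)phenyl]chroman-4-yl}-1,3-phenylene diacetate | c1(O[C@H](c2ccc(OCc3ccccc3)cc2)[C@H]2CO2)cc(OC(C)=O)c([C@@H]2C[C@@H](c3ccc(OCc4ccccc4)cc3)Oc3cc(OCc4ccccc4)ccc32)c(OC(C)=O)c1
F7 | step 2 | (R)-1-[4-(benzyloxy)phenyl]prop-2-en-1-ol | O[C@H](C=C)c1ccc(OCc2ccccc2)cc1
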